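**Retrosynthetic overview**

1. The target is a chain of five six-membered rings A–B–C–D–E joined by four CH2 bridges. Rings B, C and D are butanoylphloroglucinol units (bought as 9). Rings A and E are 2-butanoyl-3,5-dihydroxy-4,4-dimethylcyclohexa-2,5-dien-1-one units (8), bridged at C-6.
2. The two outer bridges are cut last: 2 × 8 plus bis-Mannich base 12 of the B–C–D trimer (double ortho-quinone methide capture). The two inner bridges come from bis-Mannich base 10 of 9 and 2 × 9.
3. Rings A and E are the only rings formed, both by one de novo annulation. Bonds C-2–C-3 and C-4–C-5 of the trione ring are made in one flask from keto-dioxinone 3 (supplies C-5, C-6, C-1, C-2 and the butanoyl group) and dimethylketene silyl acetal 4 (supplies C-3, C-4 and both methyl groups).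
4. Enabling feature: ring A/E is a cyclohexane-1,3,5-trione, a head-to-tail triad of acyl units. C-4 is a hydrogen-free gem-dimethyl carbon, so it can come from a tetrasubstituted ketene acetal and it blocks aromatisation and aldol closure. C-5 and C-3 are at the carboxyl oxidation level (ketene and ester carbons), and C-2 lies between two carbonyl groups (a doubly stabilised carbanion for Claisen closure).
5. Order of ring formation: ring A ≡ ring E (step 2, one preparation used twice). Rings B, C and D are never formed, only linked (step 4 inner bridges, step 6 outer bridges).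

Key step: step 2

Remark: the target has no stereocentre and is drawn as one enol tautomer of each terminal trione; all intermediates are written in the matching tautomer, and 1-(2,4,6-trihydroxyphenyl)butan-1-one (9) is taken as a purchasable compound.

**Route**

Step 1
Reactants: 1 2,2,6-trimethyl-4H-1,3-dioxin-4-one; 2 butanoyl chloride
Product: 3 2,2-dimethyl-6-(2-oxopentyl)-4H-1,3-dioxin-4-one
Conditions: 1 (2 equiv), LiN(SiMe3)2 (2 equiv), THF, −78 °C; then 2 (1 equiv), −78 → −20 °C; aq. NH4Cl
Reagents that add atoms: none
Why: The lithium dienolate of 1 should react at its γ-carbon with the acid chloride in a vinylogous crossed Claisen acylation, the second equivalent of dienolate absorbing the acidic proton of keto-dioxinone 3; no stereocentre is formed.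

Step 2
Reactants: 3 2,2-dimethyl-6-(2-oxopentyl)-4H-1,3-dioxin-4-one; 4 1-methoxy-2-methyl-1-(trimethylsilyloxy)prop-1-ene
Product: 8 2-butanoyl-3,5-dihydroxy-4,4-dimethylcyclohexa-2,5-dien-1-one (butanoylfilicinic acid), via acylketene 5 (not isolated), via silyl enol ether 6 (not isolated), via triketo ester 7 (not isolated)
Conditions: 4 (3 equiv), PhMe, 110 °C, slow addition of 3; then NaOMe (4 equiv), MeOH, 65 °C; aq. HCl
Reagents that add atoms: none
Why: Proposed new method: retro-[4+2] loss of acetone from 3 at 110 °C should give acylketene 5, whose ketene carbon is attacked by the nucleophilic, fully substituted carbon of ketene acetal 4 (asynchronous hetero-[4+2] addition with O-to-O silyl transfer) to give silyl enol ether 6 and with it the quaternary C-4–C-5 bond; methoxide then desilylates 6 to triketo ester 7 and drives the Claisen (Dieckmann-type) condensation of the doubly activated C-6 methylene of 7 onto its unconjugated ester carbon, which forms the C-2–C-3 bond. The closest known reactions are the capture of dioxinone-derived acylketenes by ketene acetals and enol ethers (hetero-Diels–Alder C-acylation) and the base-mediated Claisen cyclisation of 3,5,7-triketo esters to acylphloroglucinols; the new element is their union in one flask with a tetrasubstituted silyl ketene acetal. The only ring closed is the six-membered carbocycle, by a 6-exo-trig acyl substitution (stabilised carbanion on the ester carbonyl, methoxide lost). No stereocentre is formed, the product being achiral. The step needs C-capture of 5 ahead of attack by its own enol oxygen, and Claisen instead of aldol closure of 7: excess 4 with slow addition of 3 should keep the bimolecular C–C bond formation ahead of closure to a 4-hydroxy-2-pyranone, and the gem-dimethyl carbon of 7 carries no hydrogen, so the aldol (resorcylate) mode and aromatisation are excluded and the only six-membered closure open to a stabilised carbanion is the desired one, pulled forward by the strongly acidic trione product.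

Step 3
Reactants: 9 1-(2,4,6-trihydroxyphenyl)butan-1-one
Product: 10 1-{3,5-bis[(dimethylamino)methyl]-2,4,6-trihydroxyphenyl}butan-1-one
Conditions: CH2(NMe2)2 (2.5 equiv), 1,4-dioxane, 25 °C
Reagents that add atoms: N,N,N',N'-tetramethylmethanediamine, CN(C)CN(C)C
Why: Phenolic Mannich reaction (ortho-aminomethylation): the acidic, electron-rich ring of 9 should protonate the aminal to the iminium ion and be substituted at both free ring carbons, which are equivalent and each flanked by two hydroxyl groups, so no regiochemical or stereochemical question arises.

Step 4
Reactants: 10 1-{3,5-bis[(dimethylamino)methyl]-2,4,6-trihydroxyphenyl}butan-1-one; 9 1-(2,4,6-trihydroxyphenyl)butan-1-one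
Product: 11 1-{3,5-bis[(3-butanoyl-2,4,6-trihydroxyphenyl)methyl]-2,4,6-trihydroxyphenyl}butan-1-one
Conditions: 9 (10 equiv), 1,4-dioxane, 100 °C, N2 sweep
Reagents that add atoms: none
Why: Mannich-base alkylation through an ortho-quinone methide: thermal loss of dimethylamine from each aminomethyl arm of 10 should give a quinone methide that is captured at a free ring carbon of 9 (Friedel–Crafts-type conjugate addition), the tenfold excess of 9 keeping each outer ring monoalkylated and the nitrogen sweep removing the amine; no stereocentre is formed.

Step 5
Reactants: 11 1-{3,5-bis[(3-butanoyl-2,4,6-trihydroxyphenyl)methyl]-2,4,6-trihydroxyphenyl}butan-1-one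
Product: 12 1-{3,5-bis[(3-butanoyl-5-[(dimethylamino)methyl]-2,4,6-trihydroxyphenyl)methyl]-2,4,6-trihydroxyphenyl}butan-1-one
Conditions: CH2(NMe2)2 (3 equiv), 1,4-dioxane, 25 °C
Reagents that add atoms: N,N,N',N'-tetramethylmethanediamine, CN(C)CN(C)C
Why: Second phenolic Mannich reaction: only the two terminal rings of 11 still carry a free ring carbon, so aminomethylation can occur only there and should give the bis-electrophile precursor 12 without regiochemical ambiguity.

Step 6
Reactants: 12 1-{3,5-bis[(3-butanoyl-5-[(dimethylamino)methyl]-2,4,6-trihydroxyphenyl)methyl]-2,4,6-trihydroxyphenyl}butan-1-one; 8 2-butanoyl-3,5-dihydroxy-4,4-dimethylcyclohexa-2,5-dien-1-one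
Product: 13 1-{3,5-bis[(3-butanoyl-5-[(5-butanoyl-2,4-dihydroxy-3,3-dimethyl-6-oxocyclohexa-1,4-dien-1-yl)methyl]-2,4,6-trihydroxyphenyl)methyl]-2,4,6-trihydroxyphenyl}butan-1-one (CNP0188003.0)
Conditions: 8 (2.4 equiv), 1,4-dioxane, 90 °C, N2 sweep; dilute aq. HCl work-up
Reagents that add atoms: none
Why: Twofold Mannich-base alkylation through ortho-quinone methides: the acidic trione 8 should protonate the amino groups of 12, dimethylamine is expelled, and the only unsubstituted ring carbon of 8 (C-6, the nucleophilic carbon of a vinylogous acid) adds to each quinone methide, after which neither partner has a free ring position and the chain cannot grow further; no stereocentre is formed.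

**Compound list**

1 | 2,2,6-trimethyl-4H-1,3-dioxin-4-one | CC1=CC(=O)OC(C)(C)O1 | starting material
2 | butanoyl chloride | CCCC(=O)Cl | starting material
3 | 2,2-dimethyl-6-(2-oxopentyl)-4H-1,3-dioxin-4-one | CCCC(=O)CC1=CC(=O)OC(C)(C)O1 | intermediate
4 | 1-methoxy-2-methyl-1-(trimethylsilyloxy)prop-1-ene (dimethylketene methyl trimethylsilyl acetal) | COC(O[Si](C)(C)C)=C(C)C | starting material
5 | oct-1-ene-1,3,5-trione (butanoylacetylketene) | CCCC(=O)CC(=O)C=C=O | intermediate
6 | methyl (4Z)-2,2-dimethyl-3,7-dioxo-5-(trimethylsilyloxy)dec-4-enoate | COC(=O)C(C)(C)C(=O)/C=C(\O[Si](C)(C)C)CC(=O)CCC | intermediate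
7 | methyl 2,2-dimethyl-3,5,7-trioxodecanoate | COC(=O)C(C)(C)C(=O)CC(=O)CC(=O)CCC | intermediate
8 | 2-butanoyl-3,5-dihydroxy-4,4-dimethylcyclohexa-2,5-dien-1-one (butanoylfilicinic acid) | CCCC(=O)C1=C(O)C(C)(C)C(O)=CC1=O | intermediate
9 | 1-(2,4,6-trihydroxyphenyl)butan-1-one | CCCC(=O)c1c(O)cc(O)cc1O | starting material
10 | 1-{3,5-bis[(dimethylamino)methyl]-2,4,6-trihydroxyphenyl}butan-1-one | CCCC(=O)c1c(O)c(CN(C)C)c(O)c(CN(C)C)c1O | intermediate
11 | 1-{3,5-bis[(3-butanoyl-2,4,6-trihydroxyphenyl)methyl]-2,4,6-trihydroxyphenyl}butan-1-one | CCCC(=O)c1c(O)cc(O)c(Cc2c(O)c(Cc3c(O)cc(O)c(C(=O)CCC)c3O)c(O)c(C(=O)CCC)c2O)c1O | intermediate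
12 | 1-{3,5-bis[(3-butanoyl-5-[(dimethylamino)methyl]-2,4,6-trihydroxyphenyl)methyl]-2,4,6-trihydroxyphenyl}butan-1-one | CCCC(=O)c1c(O)c(CN(C)C)c(O)c(Cc2c(O)c(Cc3c(O)c(CN(C)C)c(O)c(C(=O)CCC)c3O)c(O)c(C(=O)CCC)c2O)c1O | intermediate
13 | 1-{3,5-bis[(3-butanoyl-5-[(5-butanoyl-2,4-dihydroxy-3,3-dimethyl-6-oxocyclohexa-1,4-dien-1-yl)methyl]-2,4,6-trihydroxyphenyl)methyl]-2,4,6-trihydroxyphenyl}butan-1-one (CNP0188003.0) | CCCC(=O)C1=C(O)C(C)(C)C(O)=C(Cc2c(O)c(Cc3c(O)c(Cc4c(O)c(CC5=C(O)C(C)(C)C(O)=C(C(=O)CCC)C5=O)c(O)c(C(=O)CCC)c4O)c(O)c(C(=O)CCC)c3O)c(O)c(C(=O)CCC)c2O)C1=O | target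

**Step count and risk**

Total steps: 6. Longest linear sequence: 4 steps (9 → 10 → 11 → 12 → 13; steps 3, 4, 5, 6). The branch 1 → 3 → 8 (steps 1 and 2) joins at step 6.

Steps most likely to fail:

Step 2 (proposed new method). Capture of the ketene in 5 by the enol oxygen of its own 1,3-diketone side chain (closure to a 4-hydroxy-2-pyranone) may outrun bimolecular C–C bond formation with the hindered tetrasubstituted nucleophile. In the second stage methoxide may cleave the non-enolisable β-keto ester of 7 (retro-Claisen) faster than the ring closes. The fallback uses known chemistry, sets out from 9 and abandons ring construction. Twofold C-methylation of one ring carbon of 9 with iodomethane and NaOMe in MeOH at 0–25 °C, the classical dearomatising geminal methylation of acylphloroglucinols to acylfilicinic acids, should give 8 directly, to be separated from mono- and trimethylated congeners by chromatography. The path comes back to the route at 8 and makes no compound outside the list (F0).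

Step 6. Expulsion of dimethylamine from the crowded terminal rings of 12 may be slow and reversible at a temperature at which the liberated amine also reopens the inner diarylmethane bridges (retro-Mannich methylene scrambling), and the second capping may stall. The fallback reverses the polarity of the union and sets out from 8. Compound 8 is aminomethylated at its free ring carbon with N,N,N',N'-tetramethylmethanediamine in CH2Cl2 at 0 °C to give 2-butanoyl-6-[(dimethylamino)methyl]-3,5-dihydroxy-4,4-dimethylcyclohexa-2,5-dien-1-one F1. This β-amino trione should lose dimethylamine near room temperature to a 6-methylene trione, a far stronger Michael acceptor than an aryl quinone methide. It is stirred (2.2 equiv) with trimer 11, taken before step 5, in 1,4-dioxane at 25–40 °C, where the free carbon of each terminal ring adds in a Michael-type Friedel–Crafts alkylation. The path bypasses 12 and comes back at 13.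

Step 4. Statistical over-alkylation is the risk: trimer 11 competes with 9 for the quinone methide and grows into tetramers and higher oligomers, or recombination of the quinone methide with dimethylamine stalls conversion. The fallback inverts the roles of the fragments and sets out from 10 and 9 with reversed stoichiometry. Compound 9 (1 equiv) is added slowly to 10 (6 equiv) in 1,4-dioxane at 100 °C, so that 9 is the nucleophile at both of its free ring carbons and each captures a quinone methide from a different molecule of 10, whose second aminomethyl arm remains. The product is 12 itself, which has no free ring carbon and cannot be alkylated further. The path skips 11 and step 5, comes back at 12, and makes no compound outside the list (F0).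

Further compounds
F0 | step 2 | none | none
F1 | step 6 | 2-butanoyl-6-[(dimethylamino)methyl]-3,5-dihydroxy-4,4-dimethylcyclohexa-2,5-dien-1-one | CCCC(=O)C1=C(O)C(C)(C)C(O)=C(CN(C)C)C1=O
F0 | step 4 | none | none
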